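## Structural features

Sceptrin is a cyclobutane with one substituent on each ring carbon. C1 and C4 (adjacent) each carry a 2-aminoimidazol-4(5)-yl ring bonded through a ring carbon, and C2 and C3 each carry a CH2NH–C(=O)–(4-bromo-1H-pyrrol-2-yl) arm. All four neighbouring pairs are trans and the molecule has a C2 axis through the midpoints of the C1–C4 and C2–C3 bonds. In this numbering the required enantiomer is (1S,2R,3R,4S), so only two stereochemical questions are independent: the trans pair C2/C3 in its absolute sense, and the pair C1/C4 relative to it. The 2-aminoimidazoles are basic, polar and easily oxidised, and the bromopyrroles would not survive hydrogenolysis or a cerium oxidant, so both heterocycles belong at the end. The real difficulty is the strained ring with four contiguous stereocentres, built from two unlike two-carbon halves in one absolute configuration. Two features make this tractable. While C1 and C4 carry carbonyl groups (the carbons that later become the imidazole carbons bonded to the ring) they are epimerisable, and all-trans is the thermodynamic arrangement, so only C2 and C3 must be set kinetically. The nitrogen of the C2 arm is three bonds from that carbonyl carbon on C1 (N–CH2–C2–C1–C), the spacing of a γ-lactam. The key step uses this to tether the two alkenes as an N-butenyl fumaramide and to close the cyclobutane as C1, C5, C6 and C7 of a 3-azabicyclo[3.2.0]heptan-2-one.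

## Logic of the disconnections

21 is cut at the two exocyclic amide C–N bonds to give 19 and two molecules of 20. The bromopyrrole is the least robust part, and the cut leaves a C2-symmetric tetraamine. The forward step must acylate the two primary amines and leave the 2-aminoimidazole nitrogens alone.

19 is traced through 18 to 16 and 17 by cutting, in each imidazole, the two C–N bonds that join the guanidine unit to the C–C pair of an α-bromoketone. Both heterocycles then arrive with their amino group in one operation. The forward step needs the arm nitrogens masked as carbamates so that they do not attack the bromoketones.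

16 is traced through 15 to 14 by cutting the bond between each ketone carbonyl and its CH2Br carbon. This one-carbon homologation reduces the problem to a C2-symmetric diester and avoids diazomethane. It demands that a stabilised sulfur ylide be acylated by two hindered secondary esters.

14 is traced through 13, 12 and 11 to 10 and 9 by reconnecting the ester carbon on C1 to the nitrogen of the C2 arm as a lactam, and by inverting C1 and C4. This turns four stereocentres into two that must be controlled. The forward steps need removal of the N-auxiliary, methanolysis at the ring carbonyl only, and base equilibration of both ester carbons to all-trans.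

9 is cut at C1–C2 and C3–C4 of the cyclobutane to give 8, an acyclic diene whose only stereocentre is the auxiliary. Two rings, two skeletal bonds and four stereocentres are gained in one step. The step must give the fused regiochemistry, the trans C2/C3 pair, and one face of the butenyl alkene.

8 is cut at the amide C–N bond to 5 and 7 (made from 6). 5 is cut at an allylic C–N bond to 3 and 4, and 3 at the other allylic C–N bond to 1 and 2. All four end points are commercial. The forward steps need monosubstitution of 1 and monoalkylation of 4.

## Other disconnections considered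

Alternative 1: The cut is at the two bonds from C2 and C3 to their side-chain carbons, installed by directed C–H functionalisation on a purchased cyclobutane.

- Forward key step: the bis(8-aminoquinolinyl) amide A2 of (1R,2R)-cyclobutane-1,2-dicarboxylic acid would be alkenylated twice with the iodostyrene A3 under Pd(OAc)2 and AgOAc to give the cis,trans,cis bis-styryl diamide A1.
- Mechanism: chelation-assisted palladation by divalent palladium, oxidative addition of A3 to a tetravalent palladium species, and reductive elimination. Each styryl group is delivered cis to its directing amide, so the relative configuration is predictable.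
- In its favour: the absolute configuration comes from an enantiopure diacid, and no photochemistry is needed. On certainty of absolute stereocontrol it is better than the chosen plan, whose auxiliary induction is untested.
- Against it: two hindered aminoquinoline amides must be removed, by the same Boc-activation tactic as the lactam opening here. Each styryl group must be degraded by ozonolysis and reductive amination, which discards a benzaldehyde per arm. The ring aldehydes formed on the way make C2 and C3 epimerisable while C1 and C4 are also α to carbonyls, so enantiopurity could erode. Stoichiometric silver is needed.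
- Comparison: both plans need a late epimerisation of C1 and C4 to reach all-trans, and both converge on a diester of the type of 14 in roughly the same number of steps, so step economy is about equal. Alternative 1 is weaker on atom economy and on reagent hazard (ozone, silver, palladium loading).

Alternative 2: The cut lies inside each imidazole, at C4–C5 and N1–C2.

- Forward key step: the all-trans dialdehyde A5 would condense with the benzylic amine A7 to a bis-aldimine, and the isocyanide A6 with K2CO3 would add twice (van Leusen) to give the bis(1,5-disubstituted imidazole) A4.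
- Mechanism: addition of the sulfonyl-stabilised anion to the imine, ring closure of nitrogen onto the isocyanide carbon, and loss of sulfinate.
- In its favour: it is two-directional, uses the C2 symmetry, runs under mild base, tolerates epimerisable aldehyde carbons (all-trans is again the thermodynamic outcome), and avoids alkylating α-bromoketones. On that last handling point it is better than the chosen endgame.
- Against it: A4 lacks both 2-amino groups. These would need twofold C2-metalation and azide transfer followed by reduction. The dimethoxybenzyl groups and four N-benzyl groups must also be removed before the bromopyrroles are attached.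
- Comparison: the step forms neither the four-membered ring nor any ring stereocentre. A5 would still have to come from a ring-forming event, for example from 14 by reduction and oxidation, so this replaces the endgame and not the key step. From a diester, the chosen route reaches protected aminoimidazoles in three steps with the amino group built in. Alternative 2 would need about twice as many, so it is poorer in step economy and equal in two-directional character.

Alternative 3: The cut is at C1–C2 of the cyclobutane, leading back to the NH-pyrrolidine A9 in which nitrogen bridges these two carbons.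

- Forward key step: N-amination of A9 by an iodonitrene (PhI(OH)OTs with ammonium carbamate) would give a 1,1-diazene that loses N2. The resulting 1,4-biradical would recombine to the cyclobutane A8.
- In its favour: A9 is the product of an azomethine ylide cycloaddition, a reaction class with mature catalytic enantiocontrol. The absolute configuration would rest on the imidazolyl-bearing carbon, which is not epimerisable. The contraction is thermal. On the source of absolute configuration it is better than the chosen plan.
- Against it: both radical termini are stabilised (heteroaryl-substituted and α-ester), which favours fragmentation to two alkenes and leakage of configuration. That loss is irreversible, whereas cleavage of the biradical in the chosen step only returns the diene. A8 is not all-trans, and its three epimerisable centres would each have to invert. The four substituents of A8 then need four different conversions: two esters to aminomethyl groups, acetyl to an aminoimidazole through a regioselective α-halogenation, and C2-amination of the existing imidazole. The symmetry of the target goes unused.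
- Comparison: both plans pass through a 1,4-biradical and both rely on thermodynamic epimerisation. Alternative 3 is longer, estimated at sixteen steps or more against thirteen.

Key step: step 4

Remarks on the structures, made before the steps:

- Correction of the photoadduct: an (E)-fumaramate that keeps its geometry gives the C7 ester exo (trans to the lactam carbonyl, cis to the C6 arm), and only then must both ester carbons be inverted later. Compound 9 is therefore drawn (1R,5R,6R,7R). A structure with the ester endo would be inconsistent with both points. Any 7-endo epimer converges in step 7.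
- Design change: the butenyl nitrogen is carried as N(Boc)2, not NHBoc, up to step 8. After auxiliary removal the lactam N–H is then the only acylatable site, so the Boc activation (step 6) can be run exhaustively instead of selectively. The step count is unchanged, because one Boc group is removed after the lactam opening instead of before the acylation.
- "Crossed" refers to the pairing of two unlike alkenes. The regiochemistry is the fused (straight) mode.
- The enantiomer of the auxiliary 4 is chosen to favour the (5R,6R) face. The two adducts are diastereomers and separable with either hand.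
- Assumption: in 18 the Boc group from 17 is drawn on the ring nitrogen remote from the cyclobutyl-bearing carbon. Its position is immaterial because step 12 removes it.

## Route

Step 1
Reactants: 1 (E)-1,4-dibromobut-2-ene; 2 di-tert-butyl iminodicarboxylate
Product: 3 di-tert-butyl N-[(E)-4-bromobut-2-en-1-yl]iminodicarbonate
Conditions: 1 (3 equiv), K2CO3, DMF, rt
Reagents that add atoms: none
Why: Gabriel-type N-alkylation of the acidic imide nitrogen by SN2 at a primary allylic bromide, with the E geometry untouched; the excess of 1 should suppress double substitution, and K2CO3 avoids the hazard of NaH in DMF.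

Step 2
Reactants: 3 di-tert-butyl N-[(E)-4-bromobut-2-en-1-yl]iminodicarbonate; 4 1-(4-methoxyphenyl)ethylamine (the enantiomer that delivers (1R,5R,6R,7R)-9 in step 4)
Product: 5 di-tert-butyl N-[(E)-4-{[1-(4-methoxyphenyl)ethyl]amino}but-2-en-1-yl]iminodicarbonate
Conditions: 4 (2.5 equiv), K2CO3, MeCN, rt
Reagents that add atoms: none
Why: SN2 N-alkylation of a primary amine; the α-branch and the excess of 4 should limit dialkylation, and the stereocentre of 4 is not involved.

Step 3
Reactants: 5 di-tert-butyl N-[(E)-4-{[1-(4-methoxyphenyl)ethyl]amino}but-2-en-1-yl]iminodicarbonate; 6 monomethyl fumarate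
Product: 8 methyl (E)-4-{[(E)-4-[bis(tert-butoxycarbonyl)amino]but-2-en-1-yl][1-(4-methoxyphenyl)ethyl]amino}-4-oxobut-2-enoate, via methyl (E)-4-chloro-4-oxobut-2-enoate 7 (not isolated)
Conditions: 6, (COCl)2, DMF (cat.), CH2Cl2, 0 °C → rt, evaporate; then 5, CH2Cl2/sat. aq NaHCO3, 0 °C
Reagents that add atoms: none
Why: Acid chloride formation followed by Schotten–Baumann N-acylation; the secondary amine is the only nucleophilic nitrogen, since the imidodicarbonate has no N–H, and acylation should outrun conjugate addition at 0 °C.

Step 4
Reactants: 8 methyl (E)-4-{[(E)-4-[bis(tert-butoxycarbonyl)amino]but-2-en-1-yl][1-(4-methoxyphenyl)ethyl]amino}-4-oxobut-2-enoate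
Product: 9 methyl (1R,5R,6R,7R)-6-{[bis(tert-butoxycarbonyl)amino]methyl}-3-[1-(4-methoxyphenyl)ethyl]-2-oxo-3-azabicyclo[3.2.0]heptane-7-carboxylate
Conditions: thioxanthone (10 mol%), degassed MeCN (5 mM), 405 nm LEDs, rt; separation from the facial diastereomer on silica
Reagents that add atoms: none
Why: This is a sensitised intramolecular [2+2] photocycloaddition of an N-alkenyl unsaturated amide, the known entry to 3-azabicyclo[3.2.0]heptan-2-ones: triplet thioxanthone (about 65 kcal/mol) should pass its energy to the fumaramate, the only low-lying acceptor, while the anisyl ring and the carbamates do not absorb at 405 nm. The triplet bonds from the carbon α to the amide carbonyl to the inner butenyl carbon in a 5-exo closure (rule of five), which forms the lactam ring and the C1–C5 bond and leaves a 1,4-biradical with one centre α to the ester; the bulky N-(1-arylethyl) group prefers the amide position syn to oxygen and so holds the butenyl arm over the fumaroyl double bond. After intersystem crossing the biradical closes the four-membered ring through C6–C7 by radical recombination, or it reverts to the open diene, which is simply excited again. C1 is fixed relative to C5 by the cis fusion that a five-four bicycle requires; C6 takes its CH2N(Boc)2 group exo, trans to the C5–C4 bond, because the radical closes on the convex face and the E geometry already places it there; C7 should also come out exo, but its configuration is of no consequence. The selectivity that matters is the face of the butenyl alkene attacked in the 5-exo step, since it fixes C5 and with it C6 in the absolute sense; it is biased, not guaranteed, by the N-stereocentre, whose C–H bond lies in the amide plane and so places methyl and anisyl on opposite faces of the forming lactam. Because the two possible adducts are diastereomers, chromatography should deliver 9 configurationally pure whatever the bias. The fused rather than bridged regiochemistry follows from the three-atom tether.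

Step 5
Reactants: 9 methyl (1R,5R,6R,7R)-6-{[bis(tert-butoxycarbonyl)amino]methyl}-3-[1-(4-methoxyphenyl)ethyl]-2-oxo-3-azabicyclo[3.2.0]heptane-7-carboxylate
Product: 10 methyl (1R,5R,6R,7R)-6-{[bis(tert-butoxycarbonyl)amino]methyl}-2-oxo-3-azabicyclo[3.2.0]heptane-7-carboxylate
Conditions: (NH4)2Ce(NO3)6 (3 equiv), MeCN/H2O (4:1), 0 °C
Reagents that add atoms: none
Why: Oxidative N-dearylmethylation: tetravalent cerium oxidises the anisyl ring by single-electron transfer, loss of the benzylic proton and a second oxidation give an N-acyliminium ion, and water cleaves it to 10 and 4-methoxyacetophenone; no alkene remains, and esters and carbamates should be inert at 0 °C. Any material that sheds one Boc group in the acidic medium is restored in step 6.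

Step 6
Reactants: 10 methyl (1R,5R,6R,7R)-6-{[bis(tert-butoxycarbonyl)amino]methyl}-2-oxo-3-azabicyclo[3.2.0]heptane-7-carboxylate
Product: 11 3-tert-butyl 7-methyl (1R,5R,6R,7R)-6-{[bis(tert-butoxycarbonyl)amino]methyl}-2-oxo-3-azabicyclo[3.2.0]heptane-3,7-dicarboxylate
Conditions: Boc2O (3 equiv), 4-(dimethylamino)pyridine (0.3 equiv), MeCN, rt
Reagents that add atoms: di-tert-butyl dicarbonate, CC(C)(C)OC(=O)OC(=O)OC(C)(C)C
Why: Nucleophile-catalysed N-acylation of the lactam, which turns the ring carbonyl into an activated acyl carbamate; it is run exhaustively because every N–H in the molecule is meant to end up Boc-substituted, so no site selectivity is needed.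

Step 7
Reactants: 11 3-tert-butyl 7-methyl (1R,5R,6R,7R)-6-{[bis(tert-butoxycarbonyl)amino]methyl}-2-oxo-3-azabicyclo[3.2.0]heptane-3,7-dicarboxylate
Product: 13 dimethyl (1S,2S,3R,4R)-3-{[bis(tert-butoxycarbonyl)amino]methyl}-4-[(tert-butoxycarbonylamino)methyl]cyclobutane-1,2-dicarboxylate, via kinetic ring-opened diester 12 (not isolated)
Conditions: NaOMe (2 equiv), MeOH, 0 °C, then 50 °C
Reagents that add atoms: methanol (delivered as sodium methoxide), CO
Why: Methanolysis of an N-Boc lactam at the strained ring carbonyl releases the carbamate and gives 12, in which each ester is still cis to the arm beside it; reversible enolisation of both ester α-carbons under the same base should then drain the mixture into the all-trans diester, the thermodynamic isomer, which is where C1 and C4 of the target are set. Partial loss of one Boc group from the imidodicarbonate would only anticipate step 8.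

Step 8
Reactants: 13 dimethyl (1S,2S,3R,4R)-3-{[bis(tert-butoxycarbonyl)amino]methyl}-4-[(tert-butoxycarbonylamino)methyl]cyclobutane-1,2-dicarboxylate
Product: 14 dimethyl (1S,2S,3R,4R)-3,4-bis[(tert-butoxycarbonylamino)methyl]cyclobutane-1,2-dicarboxylate
Conditions: LiBr (3 equiv), MeCN, 65 °C
Reagents that add atoms: none
Why: Selective cleavage of one Boc group of an N,N-di-Boc amine: lithium held between the two carbamate carbonyls promotes loss of tert-butyl as isobutene and of CO2, while mono-carbamates and methyl esters are unaffected; the neutral medium leaves the ring centres alone, and the product is C2-symmetric.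

Step 9
Reactants: 14 dimethyl (1S,2S,3R,4R)-3,4-bis[(tert-butoxycarbonylamino)methyl]cyclobutane-1,2-dicarboxylate
Product: 15 di-tert-butyl N,N'-{[(1R,2R,3S,4S)-3,4-bis{2-[dimethyl(oxo)sulfuranylidene]acetyl}cyclobutane-1,2-diyl]bis(methylene)}dicarbamate
Conditions: Me3S(O)I (6 equiv), KOtBu (5.8 equiv), THF, reflux; then 14, reflux
Reagents that add atoms: trimethylsulfoxonium iodide, C[S+](C)(C)=O.[I-]
Why: Acylation of the Corey–Chaykovsky ylide: dimethylsulfoxonium methylide adds to each ester, methoxide leaves, and a second equivalent of ylide deprotonates the adduct to a stabilised β-keto ylide that does not add again; this is the safe substitute for a diazoketone homologation. The carbamate N–H is less acidic than the conjugate acid of the ylide, and any epimerisation at the ester carbons returns to all-trans.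

Step 10
Reactants: 15 di-tert-butyl N,N'-{[(1R,2R,3S,4S)-3,4-bis{2-[dimethyl(oxo)sulfuranylidene]acetyl}cyclobutane-1,2-diyl]bis(methylene)}dicarbamate
Product: 16 di-tert-butyl N,N'-{[(1R,2R,3S,4S)-3,4-bis(bromoacetyl)cyclobutane-1,2-diyl]bis(methylene)}dicarbamate
Conditions: MsOH (2.1 equiv), LiBr (6 equiv), THF, 50 °C
Reagents that add atoms: lithium bromide, [Li+].[Br-]
Why: C-protonation of each ylide gives a β-keto sulfoxonium salt, and bromide displaces dimethyl sulfoxide by SN2 at the methylene carbon; the acid is consumed by the basic ylide carbon, so the Boc groups should survive.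

Step 11
Reactants: 16 di-tert-butyl N,N'-{[(1R,2R,3S,4S)-3,4-bis(bromoacetyl)cyclobutane-1,2-diyl]bis(methylene)}dicarbamate; 17 N-(tert-butoxycarbonyl)guanidine
Product: 18 di-tert-butyl 4,4'-[(1S,2S,3R,4R)-3,4-bis{[(tert-butoxycarbonyl)amino]methyl}cyclobutane-1,2-diyl]bis(2-amino-1H-imidazole-1-carboxylate)
Conditions: 17 (6 equiv), DMF, rt
Reagents that add atoms: none
Why: Cyclocondensation of an α-haloketone with an acylguanidine: N-alkylation at the bromomethyl carbon, closure of a second guanidine nitrogen onto the ketone and dehydration give the 2-aminoimidazole, with excess 17 taking up HBr. Once the rings form, C1 and C4 are no longer α to a carbonyl and their configuration is fixed.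

Step 12
Reactants: 18 di-tert-butyl 4,4'-[(1S,2S,3R,4R)-3,4-bis{[(tert-butoxycarbonyl)amino]methyl}cyclobutane-1,2-diyl]bis(2-amino-1H-imidazole-1-carboxylate)
Product: 19 [(1R,2R,3S,4S)-3,4-bis(2-amino-1H-imidazol-5-yl)cyclobutane-1,2-diyl]dimethanamine, handled as its tetrakis(trifluoroacetate) salt
Conditions: CF3CO2H/CH2Cl2 (1:1), rt; evaporate
Reagents that add atoms: none
Why: Acidolysis of all four tert-butyl carbamates through the tert-butyl cation; 2-aminoimidazoles and the cyclobutane are stable to the acid.

Step 13
Reactants: 19 [(1R,2R,3S,4S)-3,4-bis(2-amino-1H-imidazol-5-yl)cyclobutane-1,2-diyl]dimethanamine; 20 2,2,2-trichloro-1-(4-bromo-1H-pyrrol-2-yl)ethanone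
Product: 21 sceptrin, N,N'-{[(1R,2R,3S,4S)-3,4-bis(2-amino-1H-imidazol-5-yl)cyclobutane-1,2-diyl]bis(methylene)}bis(4-bromo-1H-pyrrole-2-carboxamide)
Conditions: 20 (2.1 equiv), Na2CO3, DMF, rt
Reagents that add atoms: none
Why: Haloform-type acyl transfer: each primary amine adds to the trichloromethyl ketone and expels trichloromethanide as chloroform, with no coupling reagent and no pyrrole protection. The 2-aminoimidazole nitrogens are delocalised, guanidine-like and weakly nucleophilic, and are expected to stay free, as is usual for this reagent class in pyrrole–imidazole alkaloid chemistry.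

## Compound list

1 | (E)-1,4-dibromobut-2-ene | BrC/C=C/CBr | starting material
2 | di-tert-butyl iminodicarboxylate | CC(C)(C)OC(=O)NC(=O)OC(C)(C)C | starting material
3 | di-tert-butyl N-[(E)-4-bromobut-2-en-1-yl]iminodicarbonate | BrC/C=C/CN(C(=O)OC(C)(C)C)C(=O)OC(C)(C)C | intermediate
4 | 1-(4-methoxyphenyl)ethylamine (one enantiomer; configuration of the auxiliary not encoded in the SMILES of 4, 5, 8 and 9) | CC(N)c1ccc(OC)cc1 | starting material
5 | di-tert-butyl N-[(E)-4-{[1-(4-methoxyphenyl)ethyl]amino}but-2-en-1-yl]iminodicarbonate | CC(NC/C=C/CN(C(=O)OC(C)(C)C)C(=O)OC(C)(C)C)c1ccc(OC)cc1 | intermediate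
6 | monomethyl fumarate | COC(=O)/C=C/C(=O)O | starting material
7 | methyl (E)-4-chloro-4-oxobut-2-enoate | COC(=O)/C=C/C(=O)Cl | intermediate (not isolated)
8 | methyl (E)-4-{[(E)-4-[bis(tert-butoxycarbonyl)amino]but-2-en-1-yl][1-(4-methoxyphenyl)ethyl]amino}-4-oxobut-2-enoate | COC(=O)/C=C/C(=O)N(C(C)c1ccc(OC)cc1)C/C=C/CN(C(=O)OC(C)(C)C)C(=O)OC(C)(C)C | intermediate
9 | methyl (1R,5R,6R,7R)-6-{[bis(tert-butoxycarbonyl)amino]methyl}-3-[1-(4-methoxyphenyl)ethyl]-2-oxo-3-azabicyclo[3.2.0]heptane-7-carboxylate (cis-fused, both substituents exo) | O=C1N(C(C)c3ccc(OC)cc3)C[C@@H]2[C@@H](CN(C(=O)OC(C)(C)C)C(=O)OC(C)(C)C)[C@@H](C(=O)OC)[C@H]12 | intermediate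
10 | methyl (1R,5R,6R,7R)-6-{[bis(tert-butoxycarbonyl)amino]methyl}-2-oxo-3-azabicyclo[3.2.0]heptane-7-carboxylate | O=C1NC[C@@H]2[C@@H](CN(C(=O)OC(C)(C)C)C(=O)OC(C)(C)C)[C@@H](C(=O)OC)[C@H]12 | intermediate
11 | 3-tert-butyl 7-methyl (1R,5R,6R,7R)-6-{[bis(tert-butoxycarbonyl)amino]methyl}-2-oxo-3-azabicyclo[3.2.0]heptane-3,7-dicarboxylate | O=C1N(C(=O)OC(C)(C)C)C[C@@H]2[C@@H](CN(C(=O)OC(C)(C)C)C(=O)OC(C)(C)C)[C@@H](C(=O)OC)[C@H]12 | intermediate
12 | dimethyl 3-{[bis(tert-butoxycarbonyl)amino]methyl}-4-[(tert-butoxycarbonylamino)methyl]cyclobutane-1,2-dicarboxylate, kinetic isomer (each ester cis to the arm beside it, esters trans, arms trans) | COC(=O)[C@@H]1[C@H](CNC(=O)OC(C)(C)C)[C@@H](CN(C(=O)OC(C)(C)C)C(=O)OC(C)(C)C)[C@H]1C(=O)OC | intermediate (not isolated)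
13 | dimethyl (1S,2S,3R,4R)-3-{[bis(tert-butoxycarbonyl)amino]methyl}-4-[(tert-butoxycarbonylamino)methyl]cyclobutane-1,2-dicarboxylate (all-trans) | COC(=O)[C@H]1[C@H](CNC(=O)OC(C)(C)C)[C@@H](CN(C(=O)OC(C)(C)C)C(=O)OC(C)(C)C)[C@@H]1C(=O)OC | intermediate
14 | dimethyl (1S,2S,3R,4R)-3,4-bis[(tert-butoxycarbonylamino)methyl]cyclobutane-1,2-dicarboxylate (all-trans, C2-symmetric) | COC(=O)[C@H]1[C@H](CNC(=O)OC(C)(C)C)[C@@H](CNC(=O)OC(C)(C)C)[C@@H]1C(=O)OC | intermediate
15 | di-tert-butyl N,N'-{[(1R,2R,3S,4S)-3,4-bis{2-[dimethyl(oxo)sulfuranylidene]acetyl}cyclobutane-1,2-diyl]bis(methylene)}dicarbamate (all-trans) | CS(C)(=O)=CC(=O)[C@H]1[C@H](CNC(=O)OC(C)(C)C)[C@@H](CNC(=O)OC(C)(C)C)[C@@H]1C(=O)C=S(C)(C)=O | intermediate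
16 | di-tert-butyl N,N'-{[(1R,2R,3S,4S)-3,4-bis(bromoacetyl)cyclobutane-1,2-diyl]bis(methylene)}dicarbamate (all-trans) | BrCC(=O)[C@H]1[C@H](CNC(=O)OC(C)(C)C)[C@@H](CNC(=O)OC(C)(C)C)[C@@H]1C(=O)CBr | intermediate
17 | N-(tert-butoxycarbonyl)guanidine | CC(C)(C)OC(=O)NC(N)=N | starting material
18 | di-tert-butyl 4,4'-[(1S,2S,3R,4R)-3,4-bis{[(tert-butoxycarbonyl)amino]methyl}cyclobutane-1,2-diyl]bis(2-amino-1H-imidazole-1-carboxylate) (all-trans) | Nc1nc([C@H]2[C@H](CNC(=O)OC(C)(C)C)[C@@H](CNC(=O)OC(C)(C)C)[C@@H]2c2cn(C(=O)OC(C)(C)C)c(N)n2)cn1C(=O)OC(C)(C)C | intermediate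
19 | [(1R,2R,3S,4S)-3,4-bis(2-amino-1H-imidazol-5-yl)cyclobutane-1,2-diyl]dimethanamine (all-trans; handled as the tetrakis(trifluoroacetate) salt) | Nc1ncc([C@H]2[C@H](CN)[C@@H](CN)[C@@H]2c2cnc(N)[nH]2)[nH]1 | intermediate
20 | 2,2,2-trichloro-1-(4-bromo-1H-pyrrol-2-yl)ethanone | O=C(c1cc(Br)c[nH]1)C(Cl)(Cl)Cl | starting material
21 | sceptrin | Nc1ncc([C@H]2[C@H](CNC(=O)c3cc(Br)c[nH]3)[C@@H](CNC(=O)c3cc(Br)c[nH]3)[C@@H]2c2cnc(N)[nH]2)[nH]1 | target

## Step count and least certain steps

Total step count: 13. Longest linear sequence: 13 steps (1 to 21); 4, 6, 17 and 20 enter as purchased materials.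

Step 4 (key step). The most likely failure is weak discrimination between the two faces of the butenyl alkene, because the controlling stereocentre sits on nitrogen three bonds from the nearest new centre, possibly together with diastereomers that do not separate. Slow energy transfer is the second risk and would first be met by a higher-energy sensitiser (xanthone or benzophenone at 365 nm), which is only a change of conditions. The fallback replaces auxiliary control by resolution and sets out from 3. Alkylation of 4-methoxybenzylamine with 3 gives di-tert-butyl N-[(E)-4-(4-methoxybenzylamino)but-2-en-1-yl]iminodicarbonate F1. Acylation with 7 gives the achiral fumaramate methyl (E)-4-{[(E)-4-[bis(tert-butoxycarbonyl)amino]but-2-en-1-yl](4-methoxybenzyl)amino}-4-oxobut-2-enoate F2. The same irradiation gives the N-(4-methoxybenzyl) bicyclic lactam as a racemate, and preparative chromatography on a chiral stationary phase supplies its (1R,5R,6R,7R) enantiomer, methyl 6-{[bis(tert-butoxycarbonyl)amino]methyl}-3-(4-methoxybenzyl)-2-oxo-3-azabicyclo[3.2.0]heptane-7-carboxylate F3. Treatment with (NH4)2Ce(NO3)6 then removes the benzyl group, and the route is rejoined at 10.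

Step 5. The likely failure is sluggish or unselective oxidation at a tertiary benzylic C–H on a hindered lactam nitrogen, with acid-induced loss of Boc groups alongside. The fallback removes the auxiliary by acidolysis and sets out from 9. Hot CF3CO2H with anisole cleaves the 1-(4-methoxyphenyl)ethyl group as its stabilised benzylic cation together with both Boc groups. This gives methyl (1R,5R,6R,7R)-6-(aminomethyl)-2-oxo-3-azabicyclo[3.2.0]heptane-7-carboxylate F4 as its trifluoroacetate. The salt is kept protonated until Boc2O is present, so that the amine does not lactamise onto the cis ester. Exhaustive acylation with Boc2O, Et3N and 4-(dimethylamino)pyridine then gives the tri-Boc compound, and the route is rejoined at 11.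

Step 9. The likely failure is incomplete acylation of the ylide by two hindered secondary methyl esters, with enolisation competing. The fallback raises the acylating power and sets out from 14. Saponification with LiOH in THF/H2O gives (1S,2S,3R,4R)-3,4-bis[(tert-butoxycarbonylamino)methyl]cyclobutane-1,2-dicarboxylic acid F5; the trans diacid cannot close to an anhydride. Carbodiimide coupling with 4-nitrophenol gives the bis(4-nitrophenyl) ester F6. This activated ester should acylate dimethylsulfoxonium methylide at 0 °C to rt, and the route is rejoined at 15.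

Step 11. The likely failure is a twofold cyclocondensation that stalls at the N-alkylated open stage, or consumption of the bromoketone by elimination and self-condensation. The fallback builds the rings from α-aminoketones and sets out from 16. NaN3 in DMF at 0 °C gives the bis(azidoacetyl) compound di-tert-butyl N,N'-{[(1R,2R,3S,4S)-3,4-bis(azidoacetyl)cyclobutane-1,2-diyl]bis(methylene)}dicarbamate F7. Hydrogenation over Pd/C in MeOH containing two equivalents of HCl gives the bis(aminoacetyl) compound as its dihydrochloride F8. Condensation with cyanamide in water at pH 4.5 and 90 °C gives the bis(2-aminoimidazole) di-tert-butyl N,N'-{[(1R,2R,3S,4S)-3,4-bis(2-amino-1H-imidazol-5-yl)cyclobutane-1,2-diyl]bis(methylene)}dicarbamate F9. CF3CO2H then removes the two carbamates, and the route is rejoined at 19.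

## Further compounds

F1 | step 4 | di-tert-butyl N-[(E)-4-(4-methoxybenzylamino)but-2-en-1-yl]iminodicarbonate | COc1ccc(CNC/C=C/CN(C(=O)OC(C)(C)C)C(=O)OC(C)(C)C)cc1
F2 | step 4 | methyl (E)-4-{[(E)-4-[bis(tert-butoxycarbonyl)amino]but-2-en-1-yl](4-methoxybenzyl)amino}-4-oxobut-2-enoate | COC(=O)/C=C/C(=O)N(Cc1ccc(OC)cc1)C/C=C/CN(C(=O)OC(C)(C)C)C(=O)OC(C)(C)C
F3 | step 4 | methyl (1R,5R,6R,7R)-6-{[bis(tert-butoxycarbonyl)amino]methyl}-3-(4-methoxybenzyl)-2-oxo-3-azabicyclo[3.2.0]heptane-7-carboxylate (formed as the racemate, this enantiomer kept after resolution) | O=C1N(Cc3ccc(OC)cc3)C[C@@H]2[C@@H](CN(C(=O)OC(C)(C)C)C(=O)OC(C)(C)C)[C@@H](C(=O)OC)[C@H]12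
F4 | step 5 | methyl (1R,5R,6R,7R)-6-(aminomethyl)-2-oxo-3-azabicyclo[3.2.0]heptane-7-carboxylate (as trifluoroacetate) | O=C1NC[C@@H]2[C@@H](CN)[C@@H](C(=O)OC)[C@H]12
F5 | step 9 | (1S,2S,3R,4R)-3,4-bis[(tert-butoxycarbonylamino)methyl]cyclobutane-1,2-dicarboxylic acid | OC(=O)[C@H]1[C@H](CNC(=O)OC(C)(C)C)[C@@H](CNC(=O)OC(C)(C)C)[C@@H]1C(=O)O
F6 | step 9 | bis(4-nitrophenyl) (1S,2S,3R,4R)-3,4-bis[(tert-butoxycarbonylamino)methyl]cyclobutane-1,2-dicarboxylate | O=C(Oc1ccc(cc1)[N+](=O)[O-])[C@H]1[C@H](CNC(=O)OC(C)(C)C)[C@@H](CNC(=O)OC(C)(C)C)[C@@H]1C(=O)Oc1ccc(cc1)[N+](=O)[O-]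
F7 | step 11 | di-tert-butyl N,N'-{[(1R,2R,3S,4S)-3,4-bis(azidoacetyl)cyclobutane-1,2-diyl]bis(methylene)}dicarbamate | [N-]=[N+]=NCC(=O)[C@H]1[C@H](CNC(=O)OC(C)(C)C)[C@@H](CNC(=O)OC(C)(C)C)[C@@H]1C(=O)CN=[N+]=[N-]
F8 | step 11 | di-tert-butyl N,N'-{[(1R,2R,3S,4S)-3,4-bis(aminoacetyl)cyclobutane-1,2-diyl]bis(methylene)}dicarbamate (as dihydrochloride) | NCC(=O)[C@H]1[C@H](CNC(=O)OC(C)(C)C)[C@@H](CNC(=O)OC(C)(C)C)[C@@H]1C(=O)CN
F9 | step 11 | di-tert-butyl N,N'-{[(1R,2R,3S,4S)-3,4-bis(2-amino-1H-imidazol-5-yl)cyclobutane-1,2-diyl]bis(methylene)}dicarbamate | Nc1ncc([C@H]2[C@H](CNC(=O)OC(C)(C)C)[C@@H](CNC(=O)OC(C)(C)C)[C@@H]2c2cnc(N)[nH]2)[nH]1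
A1 | alternative 1 | N,N'-di(quinolin-8-yl)-3,4-di[(E)-styryl]cyclobutane-1,2-dicarboxamide, cis,trans,cis | O=C(Nc1cccc2cccnc12)[C@@H]1[C@H](/C=C/c2ccccc2)[C@@H](/C=C/c2ccccc2)[C@H]1C(=O)Nc1cccc2cccnc12
A2 | alternative 1 | (1R,2R)-N,N'-di(quinolin-8-yl)cyclobutane-1,2-dicarboxamide | O=C(Nc1cccc2cccnc12)[C@@H]1CC[C@H]1C(=O)Nc1cccc2cccnc12
A3 | alternative 1 | (E)-(2-iodovinyl)benzene | I/C=C/c1ccccc1
A4 | alternative 2 | all-trans 1,2-bis(dibenzylaminomethyl)-3,4-bis[1-(2,4-dimethoxybenzyl)imidazol-5-yl]cyclobutane | COc1ccc(Cn2cncc2[C@H]2[C@H](CN(Cc3ccccc3)Cc3ccccc3)[C@@H](CN(Cc3ccccc3)Cc3ccccc3)[C@@H]2c2cncn2Cc2ccc(OC)cc2OC)c(OC)c1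
A5 | alternative 2 | all-trans 3,4-bis(dibenzylaminomethyl)cyclobutane-1,2-dicarbaldehyde | O=C[C@H]1[C@H](CN(Cc2ccccc2)Cc2ccccc2)[C@@H](CN(Cc2ccccc2)Cc2ccccc2)[C@@H]1C=O
A6 | alternative 2 | p-toluenesulfonylmethyl isocyanide | Cc1ccc(cc1)S(=O)(=O)C[N+]#[C-]
A7 | alternative 2 | 2,4-dimethoxybenzylamine | COc1ccc(CN)c(OC)c1
A8 | alternative 3 | dimethyl 3-acetyl-4-[1-(dimethylsulfamoyl)imidazol-4-yl]cyclobutane-1,2-dicarboxylate | CN(C)S(=O)(=O)n1cnc(c1)[C@H]1[C@@H](C(=O)OC)[C@H](C(=O)OC)[C@H]1C(C)=O
A9 | alternative 3 | dimethyl 4-acetyl-5-[1-(dimethylsulfamoyl)imidazol-4-yl]pyrrolidine-2,3-dicarboxylate | CN(C)S(=O)(=O)n1cnc(c1)[C@H]1N[C@@H](C(=O)OC)[C@H](C(=O)OC)[C@H]1C(C)=O
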